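**Retrosynthetic overview**
1. 31 ⇐ 26 in one pot: the amine freed at C11 adds to the cyclopentanone carbonyl C23, the C8–C23 bond breaks (retro-Claisen C→N acyl shift, 5-ring → 9-ring keto-lactam), and the lactam N–H then closes the azepanone onto the unmasked C18 aldehyde (N-acyliminium, Et3SiH).
2. 26 ⇐ acyclic tertiary β-diketone 23: ozonolysis, intramolecular aldol (C8→C4) and lactonisation build the cyclopentanone and the left lactone together.
3. 23 ⇐ γ-keto ester 21 + β-sulfinylamino aldehyde 8 (aldol, then oxidation).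
4. 21 ⇐ acid 17 (Ireland–Claisen with chirality transfer: C22, C3) + zinc homoenolate of bromo ester 18 (C7); 8 ⇐ Ellman sulfinimine 5 + silyloxyfuran 2 (vinylogous Mannich: C11, C12; hydrogenation: C14).
5. Ring order: right lactone → cyclopentanone + left lactone → nine-membered ring + azepanone.

Atom labels follow the target SMILES: C1–C2 ethyl, C3, C4, O5, C6(=O), C7(Me), C8, C9(=O), C10, C11, right lactone C12–C13–C14(Me)–C15(=O)–O16, N17, C18–C21, C22, C23(=O); target = 3R,4S,7S,8R,11S,12S,14S,22S.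

Assumption: TMSOTf-promoted addition of a 2-silyloxyfuran to an (R_S)-tert-butanesulfinyl aldimine goes through the open transition state (Re face, threo topicity); if the facial sense were opposite, (S)-sulfinamide would replace 4 and nothing else changes.

**Step 1**
Reactants: 1 3-methylfuran-2(5H)-one
Product: 2 3-methyl-2-(triisopropylsilyloxy)furan
Conditions: TIPSOTf, Et3N, CH2Cl2, 0 °C → rt
Reagents that add atoms: triisopropylsilyl trifluoromethanesulfonate, CC(C)[Si](C(C)C)(C(C)C)OS(=O)(=O)C(F)(F)F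
Why: Soft enolisation and O-silylation of the butenolide (silyl dienol ether formation) gives the aromatic 2-silyloxyfuran; no stereocentre is formed.

**Step 2**
Reactants: 3 3-(benzyloxy)propanal; 4 (R)-2-methylpropane-2-sulfinamide
Product: 5 (R,E)-N-[3-(benzyloxy)propylidene]-2-methylpropane-2-sulfinamide
Conditions: pyrrolidine (10 mol%), 4 Å MS, CH2Cl2, rt
Reagents that add atoms: none
Why: Amine-catalysed Ellman condensation of an aldehyde with the sulfinamide gives the E-sulfinimine, the sulfur stereocentre being purchased.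

**Step 3**
Reactants: 5 (R,E)-N-[3-(benzyloxy)propylidene]-2-methylpropane-2-sulfinamide; 2 3-methyl-2-(triisopropylsilyloxy)furan
Product: 6 (R)-N-{(1S)-3-(benzyloxy)-1-[(2S)-4-methyl-5-oxo-2,5-dihydrofuran-2-yl]propyl}-2-methylpropane-2-sulfinamide
Conditions: TMSOTf (20 mol%), CH2Cl2, −78 °C; aq. NaHCO3
Reagents that add atoms: none
Why: Vinylogous Mukaiyama–Mannich addition of the furan C5 to the Lewis-acid-activated sulfinimine through an open transition state, in which the sulfinyl group directs attack to the Re face (C11 S) and the usual threo topicity of silyloxyfuran additions sets C12 S.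

**Step 4**
Reactants: 6 (R)-N-{(1S)-3-(benzyloxy)-1-[(2S)-4-methyl-5-oxo-2,5-dihydrofuran-2-yl]propyl}-2-methylpropane-2-sulfinamide
Product: 7 (R)-N-{(1S)-3-hydroxy-1-[(2S,4S)-4-methyl-5-oxooxolan-2-yl]propyl}-2-methylpropane-2-sulfinamide
Conditions: H2 (3 atm), 10% Pd/C, EtOAc–MeOH, rt
Reagents that add atoms: none
Why: Heterogeneous hydrogenation adds H2 to the butenolide face opposite the C12 side chain, giving the cis-2,4-disubstituted lactone (C14 S), and benzyl ether hydrogenolysis frees the primary alcohol in the same operation.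

**Step 5**
Reactants: 7 (R)-N-{(1S)-3-hydroxy-1-[(2S,4S)-4-methyl-5-oxooxolan-2-yl]propyl}-2-methylpropane-2-sulfinamide
Product: 8 (R)-2-methyl-N-{(1S)-1-[(2S,4S)-4-methyl-5-oxooxolan-2-yl]-3-oxopropyl}propane-2-sulfinamide
Conditions: Dess–Martin periodinane, CH2Cl2, 0 °C → rt
Reagents that add atoms: none
Why: Dess–Martin oxidation of the primary alcohol to the C9 aldehyde under neutral conditions that leave the sulfinamide and lactone untouched; no stereocentre changes.

**Step 6**
Reactants: 9 (E)-pent-2-enal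
Product: 10 rac-(E)-hex-3-en-2-ol
Conditions: MeMgBr, THF, −78 → 0 °C; then H2O
Reagents that add atoms: methylmagnesium bromide, C[Mg]Br
Why: Grignard 1,2-addition to the enal gives the racemic allylic alcohol that is resolved in step 8.

**Step 7**
Reactants: 11 cyclohexene
Product: 13 methyl 6,6-dimethoxyhexanoate, via hydroperoxy acetal 12 (not isolated)
Conditions: O3, CH2Cl2–MeOH, −78 °C; TsOH·H2O (cat.), rt; then Ac2O, Et3N, 0 °C → rt
Reagents that add atoms: ozone, [O-][O+]=O; methanol, CO
Why: Schreiber ozonolysis with terminal differentiation, in which the aldehyde end is acetalised and the methoxy hydroperoxide end is dehydrated to the methyl ester; no stereocentre.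

**Step 8**
Reactants: 10 rac-(E)-hex-3-en-2-ol (2.5 equiv); 13 methyl 6,6-dimethoxyhexanoate
Product: 14 (2R,3E)-hex-3-en-2-yl 6,6-dimethoxyhexanoate
Conditions: Novozym 435 (CAL-B), 5 Å MS, heptane, 45 °C
Reagents that add atoms: none
Why: Lipase-catalysed transesterification as a kinetic resolution, CAL-B acylating only the (R)-alcohol (Kazlauskas rule) so that the (R)-allylic ester forms directly and (S)-10 stays behind.

**Step 9**
Reactants: 14 (2R,3E)-hex-3-en-2-yl 6,6-dimethoxyhexanoate
Product: 17 (2S,3S,4E)-2-(4,4-dimethoxybutyl)-3-ethylhex-4-enoic acid, via silyl ketene acetal 15 (not isolated), via trimethylsilyl ester 16 (not isolated)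
Conditions: LDA, THF, −78 °C; TMSCl/Et3N, −78 → 50 °C; aq. NaOH, then citric acid (pH 4)
Reagents that add atoms: none
Why: Ireland–Claisen rearrangement of the E(O)-enolate-derived (E)-silyl ketene acetal through a chair transition state with the carbinol methyl equatorial, which transfers the (R)-carbinol chirality to the anti pair C22 (S)/C3 (S) and leaves an E-propenyl group as the masked C4 aldehyde.

**Step 10**
Reactants: 17 (2S,3S,4E)-2-(4,4-dimethoxybutyl)-3-ethylhex-4-enoic acid; 18 methyl (2R)-3-bromo-2-methylpropanoate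
Product: 21 methyl (2S,5S,6S,7E)-5-(4,4-dimethoxybutyl)-6-ethyl-2-methyl-4-oxonon-7-enoate, via acid chloride 19 (not isolated), via organozinc bromide 20 (not isolated)
Conditions: (a) 17, 1-chloro-N,N,2-trimethylprop-1-en-1-amine, CH2Cl2, 0 °C → rt; (b) 18, Zn dust, LiCl, THF, 40 °C; (c) combine, Pd(PPh3)4 (5 mol%), THF, 0 °C → rt
Reagents that add atoms: none
Why: Negishi acyl cross-coupling of a zinc homoenolate (Tamaru–Yoshida type) with the acid chloride made under neutral Ghosez conditions, which touches neither α-stereocentre and brings in C7 (S) from the bromo ester.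

**Step 11**
Reactants: 21 methyl (2S,5S,6S,7E)-5-(4,4-dimethoxybutyl)-6-ethyl-2-methyl-4-oxonon-7-enoate; 8 (R)-2-methyl-N-{(1S)-1-[(2S,4S)-4-methyl-5-oxooxolan-2-yl]-3-oxopropyl}propane-2-sulfinamide
Product: 22 β-hydroxy ketone from C8–C9 aldol union of 21 and 8 (epimers at C8 and C9)
Conditions: LDA (1.15 equiv), THF, −78 °C; then 8 (0.9 equiv), −78 °C; AcOH
Reagents that add atoms: none
Why: Kinetic lithium enolate formation at the less substituted α-carbon (C8H2 rather than C22H) and aldol addition to the aldehyde, the two new centres being left uncontrolled because C9 is oxidised in step 12 and C8 is reset in step 13.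

**Step 12**
Reactants: 22 β-hydroxy ketone (epimers at C8 and C9)
Product: 23 tertiary β-diketone (C9 and C23 ketones flanking C8–H; C8 epimers)
Conditions: Dess–Martin periodinane, CH2Cl2, rt
Reagents that add atoms: none
Why: Dess–Martin oxidation of a β-hydroxy ketone to the 1,3-diketone, which removes the C9 centre and makes C8–H the most acidic proton of the molecule.

**Step 13**
Reactants: 23 tertiary β-diketone
Product: 26 (R)-N-{(1S)-3-[(3S,3aS,5S,6R,6aS)-5-(4,4-dimethoxybutyl)-6-ethyl-3-methyl-2,4-dioxohexahydro-2H-cyclopenta[b]furan-3a-yl]-1-[(2S,4S)-4-methyl-5-oxooxolan-2-yl]-3-oxopropyl}-2-methylpropane-2-sulfinamide, via keto aldehyde 24 (not isolated), via aldol cyclopentanol 25 (not isolated)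
Conditions: O3, CH2Cl2, −78 °C (Sudan III end point); PPh3, −78 °C → rt; then Et3N (0.3 equiv), rt
Reagents that add atoms: ozone, [O-][O+]=O
Why: Ozonolysis followed by intramolecular 5-enolexo aldol of the β-diketone carbon C8 onto the C4 aldehyde and irreversible lactonisation of the aldolate that is cis to the ester arm, which funnels the reversible aldol to the cis-fused lactone on the face away from the ethyl and C22 chains (C4 S and quaternary C8 set, all three substituents exo).

**Step 14**
Reactants: 26 bicyclic 2-acylcyclopentanone lactone (name as in step 13)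
Product: 31 target, via ammonium chloride 27 (not isolated), via NH-lactam acetal 28 (not isolated), via NH-lactam aldehyde 29 (not isolated), via N-acyl hemiaminal 30 (not isolated)
Conditions: HCl (4 M in dioxane), MeOH, 0 °C; NaOAc, MeOH–H2O (pH 5–6), 40 °C; then TFA–CH2Cl2–H2O, rt; Et3SiH, 0 °C → rt
Reagents that add atoms: none
Why: Proposed new method: the amine freed from the sulfinamide adds to the non-enolisable cyclopentanone carbonyl C23 through a six-membered carbinolamine that fragments by C8–C23 cleavage (retro-Claisen C→N acyl transfer as in Hesse-type aminolytic ring enlargement and Unsworth ring expansion, driven by amide formation) with C8 protonated on the face C23 leaves to give the 3,4-trans lactone (C8 R), after which acid unmasks the C18 aldehyde and the lactam N–H closes the azepanone through an N-acyliminium ion reduced by Et3SiH (reductive amidation), so that the nine- and seven-membered rings form in one flask.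

**Compound list**
1 | 3-methylfuran-2(5H)-one | CC1=CCOC1=O | starting material
2 | 3-methyl-2-(triisopropylsilyloxy)furan | CC1=C(O[Si](C(C)C)(C(C)C)C(C)C)OC=C1 | intermediate
3 | 3-(benzyloxy)propanal | O=CCCOCc1ccccc1 | starting material
4 | (R)-2-methylpropane-2-sulfinamide | CC(C)(C)[S@@](=O)N | starting material
5 | (R,E)-N-[3-(benzyloxy)propylidene]-2-methylpropane-2-sulfinamide | CC(C)(C)[S@@](=O)/N=C/CCOCc1ccccc1 | intermediate
6 | (R)-N-{(1S)-3-(benzyloxy)-1-[(2S)-4-methyl-5-oxo-2,5-dihydrofuran-2-yl]propyl}-2-methylpropane-2-sulfinamide | c1ccccc1COCC[C@@H]([C@@H]1C=C(C)C(=O)O1)N[S@](=O)C(C)(C)C | intermediate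
7 | (R)-N-{(1S)-3-hydroxy-1-[(2S,4S)-4-methyl-5-oxooxolan-2-yl]propyl}-2-methylpropane-2-sulfinamide | OCC[C@@H]([C@@H]1C[C@H](C)C(=O)O1)N[S@](=O)C(C)(C)C | intermediate
8 | (R)-2-methyl-N-{(1S)-1-[(2S,4S)-4-methyl-5-oxooxolan-2-yl]-3-oxopropyl}propane-2-sulfinamide | O=CC[C@@H]([C@@H]1C[C@H](C)C(=O)O1)N[S@](=O)C(C)(C)C | intermediate
9 | (E)-pent-2-enal | CC/C=C/C=O | starting material
10 | rac-(E)-hex-3-en-2-ol | CC/C=C/C(C)O | intermediate
11 | cyclohexene | C1CCC=CC1 | starting material
12 | 1-hydroperoxy-1,6,6-trimethoxyhexane | COC(CCCCC(OC)OC)OO | intermediate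
13 | methyl 6,6-dimethoxyhexanoate | COC(=O)CCCCC(OC)OC | intermediate
14 | (2R,3E)-hex-3-en-2-yl 6,6-dimethoxyhexanoate | COC(OC)CCCCC(=O)O[C@H](C)/C=C/CC | intermediate
15 | (E)-ketene trimethylsilyl acetal of 14 | COC(OC)CCC/C=C(/O[Si](C)(C)C)O[C@H](C)/C=C/CC | intermediate
16 | trimethylsilyl (2S,3S,4E)-2-(4,4-dimethoxybutyl)-3-ethylhex-4-enoate | CC[C@@H](/C=C/C)[C@H](CCCC(OC)OC)C(=O)O[Si](C)(C)C | intermediate
17 | (2S,3S,4E)-2-(4,4-dimethoxybutyl)-3-ethylhex-4-enoic acid | CC[C@@H](/C=C/C)[C@H](CCCC(OC)OC)C(=O)O | intermediate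
18 | methyl (2R)-3-bromo-2-methylpropanoate | BrC[C@H](C)C(=O)OC | starting material
19 | (2S,3S,4E)-2-(4,4-dimethoxybutyl)-3-ethylhex-4-enoyl chloride | CC[C@@H](/C=C/C)[C@H](CCCC(OC)OC)C(Cl)=O | intermediate
20 | bromo[(2R)-3-methoxy-2-methyl-3-oxopropyl]zinc | Br[Zn]C[C@H](C)C(=O)OC | intermediate
21 | methyl (2S,5S,6S,7E)-5-(4,4-dimethoxybutyl)-6-ethyl-2-methyl-4-oxonon-7-enoate | CC[C@@H](/C=C/C)[C@H](CCCC(OC)OC)C(=O)C[C@H](C)C(=O)OC | intermediate
22 | aldol adduct of 21 (C8) and 8 (C9–OH), epimers at C8 and C9 | CC[C@@H](/C=C/C)[C@H](CCCC(OC)OC)C(=O)C([C@H](C)C(=O)OC)C(O)C[C@@H]([C@@H]1C[C@H](C)C(=O)O1)N[S@](=O)C(C)(C)C | intermediate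
23 | tertiary β-diketone (C9=O, C23=O, C8–H), C8 epimers | CC[C@@H](/C=C/C)[C@H](CCCC(OC)OC)C(=O)C([C@H](C)C(=O)OC)C(=O)C[C@@H]([C@@H]1C[C@H](C)C(=O)O1)N[S@](=O)C(C)(C)C | intermediate
24 | C4 aldehyde of 23 (propenyl cleaved) | CC[C@@H](C=O)[C@H](CCCC(OC)OC)C(=O)C([C@H](C)C(=O)OC)C(=O)C[C@@H]([C@@H]1C[C@H](C)C(=O)O1)N[S@](=O)C(C)(C)C | intermediate
25 | cyclopentanol aldol adduct (C4–OH cis to the propanoate arm on C8) | CC[C@H]1[C@H](O)[C@@]([C@H](C)C(=O)OC)(C(=O)C[C@@H]([C@@H]2C[C@H](C)C(=O)O2)N[S@](=O)C(C)(C)C)C(=O)[C@H]1CCCC(OC)OC | intermediate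
26 | (R)-N-{(1S)-3-[(3S,3aS,5S,6R,6aS)-5-(4,4-dimethoxybutyl)-6-ethyl-3-methyl-2,4-dioxohexahydro-2H-cyclopenta[b]furan-3a-yl]-1-[(2S,4S)-4-methyl-5-oxooxolan-2-yl]-3-oxopropyl}-2-methylpropane-2-sulfinamide | CC[C@H]1[C@@H]2OC(=O)[C@@H](C)[C@]2(C(=O)C[C@@H]([C@@H]3C[C@H](C)C(=O)O3)N[S@](=O)C(C)(C)C)C(=O)[C@H]1CCCC(OC)OC | intermediate
27 | ammonium chloride of N-desulfinylated 26 | CC[C@H]1[C@@H]2OC(=O)[C@@H](C)[C@]2(C(=O)C[C@@H]([C@@H]3C[C@H](C)C(=O)O3)[NH3+])C(=O)[C@H]1CCCC(OC)OC.[Cl-] | intermediate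
28 | nine-membered keto NH-lactam with 4,4-dimethoxybutyl on C22 (stereocentres as in 31) | CC[C@H]1[C@@H]2OC(=O)[C@@H](C)[C@H]2C(=O)C[C@@H]([C@@H]2C[C@H](C)C(=O)O2)NC(=O)[C@H]1CCCC(OC)OC | intermediate
29 | nine-membered keto NH-lactam with 4-oxobutyl on C22 | CC[C@H]1[C@@H]2OC(=O)[C@@H](C)[C@H]2C(=O)C[C@@H]([C@@H]2C[C@H](C)C(=O)O2)NC(=O)[C@H]1CCCC=O | intermediate
30 | 18-hydroxy derivative of the target (bicyclic N-acyl hemiaminal, C18 epimers) | CC[C@H]1[C@@H]2OC(=O)[C@@H](C)[C@H]2C(=O)C[C@@H]([C@@H]2C[C@H](C)C(=O)O2)N2C(O)CCC[C@@H]1C2=O | intermediate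
31 | target | CC[C@H]1[C@@H]2OC(=O)[C@@H](C)[C@H]2C(=O)C[C@@H]([C@@H]2C[C@H](C)C(=O)O2)N2CCCC[C@@H]1C2=O | target

**Totals**
Total steps: 14. Longest linear sequence: 8 (steps 6, 8, 9, 10, 11, 12, 13, 14 from 9; the branch from 1 through steps 1, 3, 4, 5, 11–14 is equally long).

**Three steps most likely to fail**

Step 14 is the weakest. The free amine at C11 can attack the neighbouring lactone carbonyl C15 instead (O→N acyl shift to a hydroxy piperidinone). The carbinolamine at the hindered C23 may fragment slowly, and C22 may epimerise through the imine. The fallback sets out from 26 and never frees the amine. The sulfinamide N–H is deprotonated (LiHMDS, THF, −78 → 0 °C), the sulfinamide anion adds to C23, and the same retro-Claisen cleavage gives the N-sulfinyl nine-membered lactam F1. HCl in MeOH then removes the sulfinyl group from this acyl sulfinamide and gives 28, where the route is rejoined; the last stage of step 14 (TFA–H2O, then Et3SiH) leads to 31.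

Step 13 is next. Ozone may attack the enol of the β-diketone or the sulfinamide, and the tertiary diketone carbon may be a sluggish aldol donor. The fallback sets out from 21 and closes the rings before the second ketone is present. Ozonolysis of 21 (O3, then PPh3) gives the keto aldehyde F2. DBU-mediated aldol and lactonisation give the cis-fused bicyclic keto lactone F3, which carries H at C8. In parallel, 8 is oxidised (NaClO2, NaH2PO4, 2-methyl-2-butene) to the acid F4 and activated with carbonyldiimidazole as the acyl imidazolide F5. Soft enolisation of F3 (MgBr2·OEt2, i-Pr2NEt) and C-acylation at C8 from the convex face with F5 gives 26, where the route is rejoined.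

Step 3 is the third. The facial sense and the threo/erythro ratio of the vinylogous Mannich addition are not secure for this aliphatic sulfinimine. The fallback sets out from 4 and takes C12 and C14 from the chiral pool. The known lactone alcohol F6 (from L-glutamic acid) is oxidised with Dess–Martin periodinane to the aldehyde F7 and condensed with 4 to the sulfinimine F8. Allylation with allyl bromide and indium in THF (chelated chair transition state, Si face) gives the homoallyl sulfinamide F9 with C11 S. Ozonolysis of F9 gives 8, where the route is rejoined; steps 1 to 5 fall away.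

**Further compounds**
F1 | step 14 | N-[(R)-tert-butylsulfinyl] derivative of nine-membered lactam 28 | CC[C@H]1[C@@H]2OC(=O)[C@@H](C)[C@H]2C(=O)C[C@@H]([C@@H]2C[C@H](C)C(=O)O2)N([S@](=O)C(C)(C)C)C(=O)[C@H]1CCCC(OC)OC
F2 | step 13 | methyl (2S,5S,6R)-5-(4,4-dimethoxybutyl)-6-formyl-2-methyl-4-oxooctanoate | CC[C@@H](C=O)[C@H](CCCC(OC)OC)C(=O)C[C@H](C)C(=O)OC
F3 | step 13 | (3S,3aS,5S,6R,6aS)-5-(4,4-dimethoxybutyl)-6-ethyl-3-methyltetrahydro-2H-cyclopenta[b]furan-2,4(3H)-dione | CC[C@H]1[C@@H]2OC(=O)[C@@H](C)[C@@H]2C(=O)[C@H]1CCCC(OC)OC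
F4 | step 13 | (3S)-3-{[(R)-tert-butylsulfinyl]amino}-3-[(2S,4S)-4-methyl-5-oxooxolan-2-yl]propanoic acid | OC(=O)C[C@@H]([C@@H]1C[C@H](C)C(=O)O1)N[S@](=O)C(C)(C)C
F5 | step 13 | acyl imidazolide of F4 | O=C(C[C@@H]([C@@H]1C[C@H](C)C(=O)O1)N[S@](=O)C(C)(C)C)n1ccnc1
F6 | step 3 | (3S,5S)-5-(hydroxymethyl)-3-methyloxolan-2-one | OC[C@@H]1C[C@H](C)C(=O)O1
F7 | step 3 | (2S,4S)-4-methyl-5-oxooxolane-2-carbaldehyde | O=C[C@@H]1C[C@H](C)C(=O)O1
F8 | step 3 | (R,E)-2-methyl-N-{[(2S,4S)-4-methyl-5-oxooxolan-2-yl]methylidene}propane-2-sulfinamide | CC(C)(C)[S@@](=O)/N=C/[C@@H]1C[C@H](C)C(=O)O1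
F9 | step 3 | (R)-2-methyl-N-{(1S)-1-[(2S,4S)-4-methyl-5-oxooxolan-2-yl]but-3-en-1-yl}propane-2-sulfinamide | C=CC[C@@H]([C@@H]1C[C@H](C)C(=O)O1)N[S@](=O)C(C)(C)C
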